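## The problem

Amaurone A joins a 2-methoxy-3,5-dimethyl-γ-pyrone through an all-E triene to a cyclohexane in which every ring carbon is a stereocentre: C1 (side chain), C2 (Me), C3 (Me, OH), C4 (OAc), C5 (Me, OH), C6 (OH), configuration 1R,2S,3R,4R,5S,6S (these locants are used throughout). All four oxygens lie on one face (β) and the chain and the three methyl groups on the other (α), so C1/C2 are cis and the C3–C6 tetraol is all-cis. There is no stereocentre outside the ring and no obvious chiral-pool ring with this pattern, so absolute configuration must be brought in from outside and relayed around the ring. The secondary acetate at C4 sits between two tertiary carbinols while the second secondary hydroxyl (C6) stays free, so the four oxygens must be told apart, and alkoxide-forming conditions invite acetyl migration. The triene–pyrone reacts with singlet oxygen, OsO4, light and strong base, so the ring must be oxidised before the chain is attached, and any olefination that starts the chain passes through a C1 aldehyde with a β-oxygen at C6.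

The feature that makes a short route possible is this. C3, C4, C5 and C6, with methyls on C3 and C5, are the four carbons of a 1,3-diene. The C1–C2 bond with its two cis substituents is the σ bond left by disrotatory 6π closure of a hexatriene C1=C6–C5=C4–C3=C2. All four oxygens sit on the diene carbons, on the face opposite the C1/C2 substituents, which is the pattern of a 3,6-endoperoxide followed by cis-dihydroxylation of C4=C5. The centres can therefore be relayed in three events: C1/C2, then C3/C6, then C4/C5.

## Retrosynthesis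

**Pyrone union (34 ⇒ 23 + 32).** The C5′=C6′ double bond next to the pyrone is cut (side-chain carbons C1′ at the ring to C6′ at the pyrone). This leaves all polyene building until after the ring oxidations, and the pyrone partner 32 is one step from ethylpyrone 29. A cut at C1′=C2′ would instead need a branched, non-stabilised nucleophile with poor geometry control. The precursor 23 is a dienal and 32 a racemic phosphonate. The forward Horner–Wadsworth–Emmons reaction must give the E trisubstituted alkene without forming alkoxides.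

**Chain extension (23 ⇒ 19 ⇒ 17).** C3′=C4′ and C1′=C2′ are cut in turn, back to the ring aldehyde 17. The reagents are the formyl-olefination phosphonate 20 (two carbons) and the branched stabilised ylide 18 (three carbons), which sets the E trisubstituted alkene. Both are weakly basic, which is what a free triol monoacetate demands.

**Unmasking C1 (17 ⇒ 16 ⇒ 14).** The C1 aldehyde comes from a glyceraldehyde-derived dioxolane by periodic acid, and the C3/C6 hydroxyls from hydrogenolysis of the O–O bond. The order is dictated by structure. While O6 is still in the peroxide the ring has no vicinal diol for periodate to cut. Once the bicycle is opened, the C1 formyl group is equatorial and thermodynamically secure; in bicyclic 16 it is compressed against the C5 methyl.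

**Telling the oxygens apart (14 ⇒ 13 ⇒ 12).** The C4–O and C5–O bonds are cut back to the alkene of endoperoxide 12, and the acetate is removed. With O3 and O6 tied in the peroxide, the only acylable hydroxyl of 13 is C4–OH, so the peroxide bridge is the only protecting group the ring needs. Dihydroxylation must occur on the face of the O–O bridge, which the C1/C2 substituents should enforce.

**Key disconnection (12 ⇒ 10, via 11).** The two C–O bonds of the peroxide and the C1–C2 σ bond are cut, which unravels the bicycle to the acyclic triene 10. Stepwise ring constructions would set C1, C2, C3 and C6 one at a time. Here orbital symmetry gives cis-C1/C2, and the two new substituents steer singlet oxygen to the other face. Triene 10 has one stereocentre, the dioxolane carbon from the chiral pool, which must bias the direction of disrotation and is later excised as the aldehyde carbon.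

**Triene assembly (10 ⇒ 8 + 9; 8 ⇒ 5 + 3; 3 ⇒ 1; 5 ⇒ 4).** The C3–C4 and C5–C6 single bonds between sp2 carbons are cut. The Z trisubstituted central alkene is the hard part of the triene. It is taken ready-made from syn-bromoboration of propyne (1 → 3, via 2), so both couplings (Negishi, then Suzuki–Miyaura with bromide 9) only need to proceed with retention. Alkyne 5 is one step from (S)-glyceraldehyde acetonide 4.

**Pyrone (32 ⇒ 29 ⇒ 28 ⇒ 27 ⇒ 24 + 25).** The C–P bond is cut, then the O-methyl, then the lactone C–O bond, then the C4–C5 bond of the triketide. This is the standard polypropionate pyrone sequence from β-keto ester 24 and amide 25.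

## Roads not taken

**Alternative 1:** the most obvious plan keeps the side-chain cut but builds the core by stepwise functionalisation of a carbocycle. 2,4-Dimethylphenol A1 is dearomatised to p-quinol A2 (C3 carbinol and C6 carbonyl in place). Conjugate methylation at C2, enolate acylation at C1, dihydroxylation of the remaining enone and ketone reduction follow. The forward key step is dearomatisation plus conjugate addition. The chosen plan is better for three reasons. A methyl nucleophile is expected to add to A2 syn to the carbinol oxygen (hydroxyl delivery or electrostatic control), whereas the target has C2–Me anti to C3–O. A2 is chiral and racemic, with no symmetry to break. Each of the six centres would need its own step and its own argument.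

**Alternative 2:** a Diels–Alder route cuts C1–C6 and C2–C3. 2,4-Dimethylfuran A3 and ethyl but-2-ynoate A4 would give oxanorbornadiene A5 with all nine ring carbons placed. Exo hydrogenation and exo dihydroxylation would set C1, C2, C4 and C5. The chosen plan is better because the bridging oxygen of A5 is a single atom: it can end up on C3 or C6 but not both, and opening it by β-elimination destroys C1. The required regiochemistry also puts the two methyl-bearing carbons adjacent against sterics, and nothing controls absolute configuration. The peroxide bridge of 12 is the two-oxygen version of the same idea.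

**Alternative 3:** the biosynthesis followed to the letter. The complete pyrone hexaene A6 would be cyclised and the ring diene then oxidised. The cut and the forward key step (6π closure) are the same as in the chosen plan. The chosen plan is better because singlet oxygen and OsO4 cannot distinguish the ring diene from the electron-rich side-chain triene. A6 also carries a Z trisubstituted alkene inside a light-sensitive hexaene and offers no handle for absolute control. Truncating the polyene to 10 and attaching the chain after oxidation removes all three problems.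

Key step: step 5

Remarks (assumptions):
- The sense of induction by the dioxolane in step 5 is a prediction from a staggered transition-state model, not a known result; both enantiomers of glyceraldehyde acetonide are commercial.
- Compounds 1, 4, 9, 18, 20, 24 and 25 and all reagents named under Conditions are taken as commercially available.

## Steps

Step 1
Reactants: 1 propyne
Product: 3 2-[(Z)-2-bromoprop-1-en-1-yl]-4,4,5,5-tetramethyl-1,3,2-dioxaborolane, via (Z)-(2-bromoprop-1-enyl)dibromoborane 2 (not isolated)
Conditions: BBr3, CH2Cl2, −78 °C → rt; then pinacol, CH2Cl2, −78 °C → rt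
Reagents that add atoms: boron tribromide BrB(Br)Br; pinacol CC(C)(O)C(C)(C)O
Why: Syn-bromoboration of a terminal alkyne puts Br on the internal and B on the terminal carbon, cis to each other, which fixes the Z trisubstituted alkene (future C5=C4); pinacol exchange gives a stable boronate.

Step 2
Reactants: 4 (4S)-2,2-dimethyl-1,3-dioxolane-4-carbaldehyde
Product: 5 (4R)-4-ethynyl-2,2-dimethyl-1,3-dioxolane
Conditions: dimethyl (1-diazo-2-oxopropyl)phosphonate, K2CO3, MeOH, 0 °C → rt
Reagents that add atoms: dimethyl (1-diazo-2-oxopropyl)phosphonate CC(=O)C(=[N+]=[N-])P(=O)(OC)OC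
Why: Seyferth–Gilbert homologation in its Ohira–Bestmann form; the mild carbonate conditions should leave the α-alkoxy stereocentre intact (the descriptor changes from S to R only through CIP priorities).

Step 3
Reactants: 5 (4R)-4-ethynyl-2,2-dimethyl-1,3-dioxolane; 3 2-[(Z)-2-bromoprop-1-en-1-yl]-4,4,5,5-tetramethyl-1,3,2-dioxaborolane
Product: 8 2-[(1Z,3E)-4-[(4R)-2,2-dimethyl-1,3-dioxolan-4-yl]-2-methylbuta-1,3-dien-1-yl]-4,4,5,5-tetramethyl-1,3,2-dioxaborolane, via alkenylzirconocene chloride 6 (not isolated), via alkenylzinc chloride 7 (not isolated)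
Conditions: Cp2Zr(H)Cl, THF, rt; ZnCl2, 0 °C; then 3, Pd(P(t-Bu)3)2 (zerovalent palladium, 3 mol %), THF, rt
Reagents that add atoms: none
Why: Syn-hydrozirconation places the metal on the terminal carbon (E alkenyl); transmetalation to zinc and Negishi coupling at the C–Br bond of 3 proceed with retention on both partners, and the boronate is inert without base.

Step 4
Reactants: 8 the dienylboronate; 9 (E)-2-bromobut-2-ene
Product: 10 (4R)-4-[(1E,3Z,5E)-3,5-dimethylhepta-1,3,5-trien-1-yl]-2,2-dimethyl-1,3-dioxolane
Conditions: PdCl2(DPEphos) (3 mol %), CsF, THF, 23 °C, dark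
Reagents that add atoms: none
Why: Suzuki–Miyaura coupling with retention of both alkene geometries completes the (E,Z,E)-triene; room temperature avoids premature electrocyclisation.

Step 5
Reactants: 10 (4R)-4-[(1E,3Z,5E)-3,5-dimethylhepta-1,3,5-trien-1-yl]-2,2-dimethyl-1,3-dioxolane
Product: 12 (4R)-4-[(1S,2S,3R,6S)-3,6-epidioxy-2,3,5-trimethylcyclohex-4-en-1-yl]-2,2-dimethyl-1,3-dioxolane, via cis-cyclohexadiene 11 (not isolated)
Conditions: PhMe (degassed), 100 °C; then CH2Cl2, 0 °C, O2, tetraphenylporphyrin (cat.), visible light; chromatography (separation of the minor diastereomer)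
Reagents that add atoms: dioxygen O=O
Why: Heat drives a thermal disrotatory 6π electrocyclisation of the (E,Z,E)-triene (closest known type: (2E,4Z,6E)-octatrienes closing to cis-5,6-disubstituted cyclohexa-1,3-dienes), which closes the carbocycle by forming the C1–C2 σ bond and, by orbital symmetry, places the dioxolanyl and methyl groups cis. The direction of disrotation, and hence the absolute configuration of C1 and C2, is set by the (4R)-dioxolane carbon on C1: in the staggered transition state its C–H should sit inside toward C6–H, its C–O bond antiperiplanar to the forming bond and its CH2O arm outside, which leads to (1S,2S)-11; this induction need only be moderate, because the other diastereomer is separable at the stage of 12 and each diastereomer is a single enantiomer. Without isolation, sensitised singlet oxygen adds to the cisoid ring diene in a suprafacial [4+2] cycloaddition (closest known type: α-terpinene to ascaridole), which closes the 1,2-dioxane ring across C3 and C6 and makes both C–O bonds necessarily cis. The oxygen should approach the face opposite the two cis substituents on C1 and C2, one of which is pseudoaxial, so C3 and C6 are relayed from C1/C2. Selectivities needed: [4+2] over the ene reaction (secured by the s-cis-locked diene), closure before any [1,5]-hydrogen shift (100 °C is well below what such shifts in cyclohexadienes require), and no second alkene for singlet oxygen (11 has none).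

Step 6
Reactants: 12 the endoperoxide
Product: 13 (4R)-4-[(1S,2S,3R,4S,5R,6S)-3,6-epidioxy-4,5-dihydroxy-2,3,5-trimethylcyclohexyl]-2,2-dimethyl-1,3-dioxolane
Conditions: OsO4 (5 mol %), NMO, citric acid, t-BuOH–H2O, rt
Reagents that add atoms: N-methylmorpholine N-oxide C[N+]1([O-])CCOCC1; water O; osmium tetroxide (catalytic oxygen carrier) O=[Os](=O)(=O)=O
Why: Catalytic syn-dihydroxylation of the 2,3-dioxabicyclo[2.2.2]oct-5-ene alkene; the α-face of C4=C5 is covered by the C1 and C2 substituents on the neighbouring two-carbon bridge, so osmium should add from the face of the O–O bridge and set C4 and C5 with both hydroxyls cis to the peroxide oxygens. The citric acid buffer keeps N-methylmorpholine protonated so that it cannot trigger Kornblum–DeLaMare opening at C6–H.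

Step 7
Reactants: 13 the peroxy diol
Product: 14 (4R)-4-[(1S,2S,3R,4S,5R,6S)-4-acetoxy-3,6-epidioxy-5-hydroxy-2,3,5-trimethylcyclohexyl]-2,2-dimethyl-1,3-dioxolane
Conditions: Ac2O, DMAP (cat.), pyridine, CH2Cl2, 0 °C
Reagents that add atoms: acetic anhydride CC(=O)OC(C)=O
Why: DMAP-catalysed acylation; O3 and O6 are locked in the peroxide and C5–OH is tertiary, so C4–OH is the only hydroxyl that can be acetylated.

Step 8
Reactants: 14 the peroxy acetate
Product: 16 (1R,2S,3R,4S,5R,6S)-4-acetoxy-3,6-epidioxy-5-hydroxy-2,3,5-trimethylcyclohexane-1-carbaldehyde, via side-chain diol 15 (not isolated)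
Conditions: H5IO6, EtOAc, 0 °C → rt; filtered and used crude
Reagents that add atoms: none
Why: Periodic acid hydrolyses the terminal acetonide and cleaves the liberated 1,2-diol in one flask (glycol cleavage); the ring has no free vicinal diol at this stage, so only the side chain is cut and the controller stereocentre becomes the aldehyde carbon C1′.

Step 9
Reactants: 16 the bicyclic aldehyde
Product: 17 (1R,2S,3R,4R,5S,6S)-4-acetoxy-3,5,6-trihydroxy-2,3,5-trimethylcyclohexane-1-carbaldehyde
Conditions: H2 (1 atm), Pd/C, EtOAc, rt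
Reagents that add atoms: none
Why: Hydrogenolysis of the dialkyl peroxide O–O bond leaves both C–O bonds, and so C3 and C6, untouched; the aliphatic aldehyde should survive. In the resulting chair the formyl group is equatorial and its epimer would be 1,3-diaxial to the C3 and C5 hydroxyls, so C1 is thermodynamically secured from here on.

Step 10
Reactants: 17 the triol aldehyde; 18 2-(triphenylphosphoranylidene)propanal
Product: 19 (2E)-3-[(1R,2S,3R,4R,5S,6S)-4-acetoxy-3,5,6-trihydroxy-2,3,5-trimethylcyclohexyl]-2-methylprop-2-enal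
Conditions: PhMe, 80 °C
Reagents that add atoms: none
Why: Wittig olefination with a stabilised α-branched ylide gives the E trisubstituted enal (ring trans to CHO); the ylide is too weakly basic to deprotonate the carbinols or to drive β-elimination of the C6 hydroxyl.

Step 11
Reactants: 19 the enal; 20 diethyl [2-(cyclohexylamino)vinyl]phosphonate
Product: 23 (2E,4E)-5-[(1R,2S,3R,4R,5S,6S)-4-acetoxy-3,5,6-trihydroxy-2,3,5-trimethylcyclohexyl]-4-methylpenta-2,4-dienal, via sodium aza-enolate 21 (not isolated), via unsaturated cyclohexylimine 22 (not isolated)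
Conditions: 20, NaH, THF, 0 °C; then 19, 0 °C → rt; aq. oxalic acid, rt
Reagents that add atoms: water O
Why: Horner–Wadsworth–Emmons formyl-olefination: the stabilised phosphonate anion gives the E unsaturated imine, which cannot react a second time (no over-homologation) and is hydrolysed by aqueous oxalic acid; the anion should not deprotonate the carbinols, so the acetate should stay on C4.

Step 12
Reactants: 24 methyl 2-methyl-3-oxopentanoate; 25 N-methoxy-N-methylpropanamide
Product: 27 methyl 2,4-dimethyl-3,5-dioxoheptanoate, via keto ester dianion 26 (not isolated)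
Conditions: NaH, THF, 0 °C; n-BuLi, −10 °C; then 25, −78 → 0 °C; aq. NH4Cl
Reagents that add atoms: none
Why: γ-Acylation of a β-keto ester dianion (the more basic terminal carbanion reacts); the N-methoxy-N-methylamide stops at the ketone level. The two stereocentres are of no consequence, as both become sp2.

Step 13
Reactants: 27 methyl 2,4-dimethyl-3,5-dioxoheptanoate
Product: 28 6-ethyl-4-hydroxy-3,5-dimethyl-2H-pyran-2-one
Conditions: DBU, PhMe, reflux
Reagents that add atoms: none
Why: Enol lactonisation of the 3,5-diketo ester (O-acylation by the δ-enol with loss of methanol) gives the 4-hydroxy-2-pyrone.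

Step 14
Reactants: 28 6-ethyl-4-hydroxy-3,5-dimethyl-2H-pyran-2-one
Product: 29 6-ethyl-2-methoxy-3,5-dimethyl-4H-pyran-4-one
Conditions: MeOTf, CH2Cl2, rt; aq. NaHCO3
Reagents that add atoms: methyl trifluoromethanesulfonate COS(=O)(=O)C(F)(F)F
Why: A hard methylating agent alkylates the lactone carbonyl oxygen of the neutral hydroxypyrone; loss of the proton then gives the 2-methoxy-4-pyranone and not the 4-methoxy-2-pyranone, as is usual for 3,5-dimethyl-4-hydroxy-2-pyrones.

Step 15
Reactants: 29 6-ethyl-2-methoxy-3,5-dimethyl-4H-pyran-4-one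
Product: 32 diethyl [1-(6-methoxy-3,5-dimethyl-4-oxo-4H-pyran-2-yl)ethyl]phosphonate (racemic), via lithiated pyrone 30 (not isolated), via phosphonite 31 (not isolated)
Conditions: LiHMDS, THF, −78 °C; ClP(OEt)2, −78 → 0 °C; then H2O2 (30 % aq.), 0 °C
Reagents that add atoms: diethyl chlorophosphite CCOP(Cl)OCC; hydrogen peroxide OO
Why: Deprotonation at the vinylogous α-position (CH2 of the 6-ethyl group), C-phosphinylation of the extended enolate by the soft trivalent phosphorus chloride, and oxidation to the phosphonate; the new stereocentre is racemic and disappears in step 16.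

Step 16
Reactants: 23 the dienal; 32 the pyronyl phosphonate
Product: 34 amaurone A, 6-[(2E,4E,6E)-7-[(1R,2S,3R,4R,5S,6S)-4-acetoxy-3,5,6-trihydroxy-2,3,5-trimethylcyclohexyl]-6-methylhepta-2,4,6-trien-2-yl]-2-methoxy-3,5-dimethyl-4H-pyran-4-one, via lithium phosphonate 33 (not isolated)
Conditions: 32, LiHMDS, THF, −78 °C; then 23, −78 → 0 °C; aq. NH4Cl; dark
Reagents that add atoms: none
Why: Horner–Wadsworth–Emmons olefination with an α-branched, pyrone-stabilised phosphonate anion; E geometry (pyrone trans to the chain) is expected from the thermodynamic control usual for stabilised phosphonates, and the anion is too weak a base to deprotonate the carbinols, so acetyl migration is not expected.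

## Compound list

1 | propyne | CC#C | starting material
2 | (Z)-(2-bromoprop-1-en-1-yl)dibromoborane | C/C(Br)=C/B(Br)Br | intermediate
3 | 2-[(Z)-2-bromoprop-1-en-1-yl]-4,4,5,5-tetramethyl-1,3,2-dioxaborolane | C/C(Br)=C/B1OC(C)(C)C(C)(C)O1 | intermediate
4 | (4S)-2,2-dimethyl-1,3-dioxolane-4-carbaldehyde | CC1(C)OC[C@H](O1)C=O | starting material
5 | (4R)-4-ethynyl-2,2-dimethyl-1,3-dioxolane | CC1(C)OC[C@H](O1)C#C | intermediate
6 | chlorobis(cyclopentadienyl)[(E)-2-[(4R)-2,2-dimethyl-1,3-dioxolan-4-yl]ethenyl]zirconium | CC1(C)OC[C@H](O1)/C=C/[Zr](Cl)(C2C=CC=C2)C2C=CC=C2 | intermediate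
7 | chloro[(E)-2-[(4R)-2,2-dimethyl-1,3-dioxolan-4-yl]ethenyl]zinc | CC1(C)OC[C@H](O1)/C=C/[Zn]Cl | intermediate
8 | 2-[(1Z,3E)-4-[(4R)-2,2-dimethyl-1,3-dioxolan-4-yl]-2-methylbuta-1,3-dien-1-yl]-4,4,5,5-tetramethyl-1,3,2-dioxaborolane | CC1(C)OC[C@H](O1)/C=C/C(C)=C\B1OC(C)(C)C(C)(C)O1 | intermediate
9 | (E)-2-bromobut-2-ene | C/C=C(\C)Br | starting material
10 | (4R)-4-[(1E,3Z,5E)-3,5-dimethylhepta-1,3,5-trien-1-yl]-2,2-dimethyl-1,3-dioxolane | CC1(C)OC[C@H](O1)/C=C/C(C)=C\C(C)=C\C | intermediate
11 | (4R)-2,2-dimethyl-4-[(1S,2S)-2,3,5-trimethylcyclohexa-3,5-dien-1-yl]-1,3-dioxolane | CC1(C)OC[C@H](O1)[C@@H]2[C@H](C)C(C)=CC(C)=C2 | intermediate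
12 | (4R)-4-[(1S,2S,3R,6S)-3,6-epidioxy-2,3,5-trimethylcyclohex-4-en-1-yl]-2,2-dimethyl-1,3-dioxolane | CC1(C)OC[C@H](O1)[C@@H]2[C@H](C)[C@]3(C)C=C(C)[C@H]2OO3 | intermediate
13 | (4R)-4-[(1S,2S,3R,4S,5R,6S)-3,6-epidioxy-4,5-dihydroxy-2,3,5-trimethylcyclohexyl]-2,2-dimethyl-1,3-dioxolane | CC1(C)OC[C@H](O1)[C@@H]2[C@H](C)[C@]3(C)[C@@H](O)[C@@](C)(O)[C@H]2OO3 | intermediate
14 | (4R)-4-[(1S,2S,3R,4S,5R,6S)-4-acetoxy-3,6-epidioxy-5-hydroxy-2,3,5-trimethylcyclohexyl]-2,2-dimethyl-1,3-dioxolane | CC1(C)OC[C@H](O1)[C@@H]2[C@H](C)[C@]3(C)[C@@H](OC(C)=O)[C@@](C)(O)[C@H]2OO3 | intermediate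
15 | (1R)-1-[(1S,2S,3R,4S,5R,6S)-4-acetoxy-3,6-epidioxy-5-hydroxy-2,3,5-trimethylcyclohexyl]ethane-1,2-diol | OC[C@H](O)[C@@H]1[C@H](C)[C@]2(C)[C@@H](OC(C)=O)[C@@](C)(O)[C@H]1OO2 | intermediate
16 | (1R,2S,3R,4S,5R,6S)-4-acetoxy-3,6-epidioxy-5-hydroxy-2,3,5-trimethylcyclohexane-1-carbaldehyde | O=C[C@@H]1[C@H](C)[C@]2(C)[C@@H](OC(C)=O)[C@@](C)(O)[C@H]1OO2 | intermediate
17 | (1R,2S,3R,4R,5S,6S)-4-acetoxy-3,5,6-trihydroxy-2,3,5-trimethylcyclohexane-1-carbaldehyde | O=C[C@@H]1[C@H](C)[C@@](C)(O)[C@@H](OC(C)=O)[C@@](C)(O)[C@H]1O | intermediate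
18 | 2-(triphenylphosphoranylidene)propanal | CC(C=O)=P(c1ccccc1)(c1ccccc1)c1ccccc1 | starting material
19 | (2E)-3-[(1R,2S,3R,4R,5S,6S)-4-acetoxy-3,5,6-trihydroxy-2,3,5-trimethylcyclohexyl]-2-methylprop-2-enal | O=C/C(C)=C/[C@@H]1[C@H](C)[C@@](C)(O)[C@@H](OC(C)=O)[C@@](C)(O)[C@H]1O | intermediate
20 | diethyl [2-(cyclohexylamino)vinyl]phosphonate | CCOP(=O)(OCC)/C=C/NC1CCCCC1 | starting material
21 | sodium salt of 20 (phosphonate aza-enolate) | [Na+].CCOP(=O)(OCC)[CH-]C=NC1CCCCC1 | intermediate
22 | (2E,4E)-N-cyclohexyl-5-[(1R,2S,3R,4R,5S,6S)-4-acetoxy-3,5,6-trihydroxy-2,3,5-trimethylcyclohexyl]-4-methylpenta-2,4-dien-1-imine | C1CCC(CC1)N=C/C=C/C(C)=C/[C@@H]2[C@H](C)[C@@](C)(O)[C@@H](OC(C)=O)[C@@](C)(O)[C@H]2O | intermediate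
23 | (2E,4E)-5-[(1R,2S,3R,4R,5S,6S)-4-acetoxy-3,5,6-trihydroxy-2,3,5-trimethylcyclohexyl]-4-methylpenta-2,4-dienal | O=C/C=C/C(C)=C/[C@@H]1[C@H](C)[C@@](C)(O)[C@@H](OC(C)=O)[C@@](C)(O)[C@H]1O | intermediate
24 | methyl 2-methyl-3-oxopentanoate | CCC(=O)C(C)C(=O)OC | starting material
25 | N-methoxy-N-methylpropanamide | CCC(=O)N(C)OC | starting material
26 | sodium lithium dianion of methyl 2-methyl-3-oxopentanoate | [Na+].[Li+].C[CH-]C(=O)[C-](C)C(=O)OC | intermediate
27 | methyl 2,4-dimethyl-3,5-dioxoheptanoate | CCC(=O)C(C)C(=O)C(C)C(=O)OC | intermediate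
28 | 6-ethyl-4-hydroxy-3,5-dimethyl-2H-pyran-2-one | CCc1oc(=O)c(C)c(O)c1C | intermediate
29 | 6-ethyl-2-methoxy-3,5-dimethyl-4H-pyran-4-one | CCc1oc(OC)c(C)c(=O)c1C | intermediate
30 | lithium salt of 29 deprotonated at the ethyl CH2 | [Li+].C[CH-]c1oc(OC)c(C)c(=O)c1C | intermediate
31 | diethyl [1-(6-methoxy-3,5-dimethyl-4-oxo-4H-pyran-2-yl)ethyl]phosphonite (racemic) | CCOP(OCC)C(C)c1oc(OC)c(C)c(=O)c1C | intermediate
32 | diethyl [1-(6-methoxy-3,5-dimethyl-4-oxo-4H-pyran-2-yl)ethyl]phosphonate (racemic) | CCOP(=O)(OCC)C(C)c1oc(OC)c(C)c(=O)c1C | intermediate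
33 | lithium salt of 32 | [Li+].CCOP(=O)(OCC)[C-](C)c1oc(OC)c(C)c(=O)c1C | intermediate
34 | amaurone A | COc1oc(/C(C)=C/C=C/C(C)=C/[C@@H]2[C@H](C)[C@@](C)(O)[C@@H](OC(C)=O)[C@@](C)(O)[C@H]2O)c(C)c(=O)c1C | target

## Step count and least certain steps

Total: 16 steps. Longest linear sequence: 11 steps (4 → 5 → 8 → 10 → 12 → 13 → 14 → 16 → 17 → 19 → 23 → 34; steps 2–11 and 16).

**Step 5 (key step).** The most likely failure is weak or reversed facial bias in the disrotatory closure, because the controlling stereocentre acts across an E alkene with only hydrogen as the cis partner. A competing ene reaction of singlet oxygen at the ring methyl groups is a lesser risk. A weak bias only costs material, since the diastereomers are separable. A reversed bias is answered by using the dioxolane as an empirically chosen resolving handle from the other chiral-pool series. The fallback sets out from boronate 3 and bromide 9 and rejoins at aldehyde 16, where the auxiliary carbon has been excised.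
- Commercial (4R)-2,2-dimethyl-1,3-dioxolane-4-carbaldehyde F1 is homologated to (4S)-4-ethynyl-2,2-dimethyl-1,3-dioxolane F2.
- Hydrozirconation to alkenylzirconocene chloride F3, transmetalation to alkenylzinc chloride F4 and coupling with 3 give dienylboronate F5.
- Coupling with 9 gives triene F6.
- Heating gives the (1S,2S)-cyclohexadiene F7 carrying the (4S)-dioxolane, and photo-oxygenation gives endoperoxide F8.
- Dihydroxylation gives diol F9 and acetylation gives acetate F10.
- Periodic acid, by way of side-chain diol F11, returns the route at 16.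

**Step 6.** The most likely failure is slow osmylation, or addition from the wrong face. Attack syn to the O–O bridge runs against the intrinsic preference of unhindered dioxabicyclooctenes, and it pushes the C5 methyl toward the C1 substituent. The fallback sets out from endoperoxide 12 and oxidises the relaxed monocycle under hydroxyl direction.
- Thiourea in MeOH gives ene-diol F12.
- TBSCl/imidazole silylates the only secondary hydroxyl to give silyl ether F13.
- OsO4·TMEDA in CH2Cl2 at −78 °C, hydrogen-bonded to the tertiary C3 hydroxyl and kept off the α-face by the axial C2 methyl, should give triol F14.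
- Acetylation gives acetate F15.
- Periodic acid gives, via side-chain diol F16, silyloxy aldehyde F17.
- HF·pyridine returns the route at 17.

**Step 8 (with step 9).** The most likely failure is epimerisation at C1, or β-elimination across C1–C6 with loss of the peroxide. In the bicycle the formyl group is compressed against the C5 methyl and has a β-peroxy leaving group. The fallback sets out from acetate 14 and opens the bicycle before the aldehyde exists.
- H2 over Pd/C gives triol F18.
- TBSOTf/2,6-lutidine at −78 °C converts F18 into the silyl ether acetate F15.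
- Periodic acid takes F15 through side-chain diol F16 to silyloxy aldehyde F17, and HF·pyridine returns the route at 17.

**Step 16.** The most likely failure is erosion of E selectivity at the new trisubstituted alkene, or base-induced damage (acetyl migration, vinylogous deprotonation at C1) if the anion proves more basic than expected. The fallback sets out from pyrone 29 and replaces the metalated phosphonate by a neutral, isolable ylide.
- Radical bromination (NBS, AIBN) gives 6-(1-bromoethyl)-2-methoxy-3,5-dimethyl-4H-pyran-4-one F19.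
- Triphenylphosphine gives phosphonium bromide F20.
- Aqueous NaOH gives the stabilised ylide F21.
- Heating F21 with dienal 23 in toluene without added base returns the route at 34.

## Further compounds

F1 | step 5 | (4R)-2,2-dimethyl-1,3-dioxolane-4-carbaldehyde | CC1(C)OC[C@@H](O1)C=O
F2 | step 5 | (4S)-4-ethynyl-2,2-dimethyl-1,3-dioxolane | CC1(C)OC[C@@H](O1)C#C
F3 | step 5 | chlorobis(cyclopentadienyl)[(E)-2-[(4S)-2,2-dimethyl-1,3-dioxolan-4-yl]ethenyl]zirconium | CC1(C)OC[C@@H](O1)/C=C/[Zr](Cl)(C2C=CC=C2)C2C=CC=C2
F4 | step 5 | chloro[(E)-2-[(4S)-2,2-dimethyl-1,3-dioxolan-4-yl]ethenyl]zinc | CC1(C)OC[C@@H](O1)/C=C/[Zn]Cl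
F5 | step 5 | 2-[(1Z,3E)-4-[(4S)-2,2-dimethyl-1,3-dioxolan-4-yl]-2-methylbuta-1,3-dien-1-yl]-4,4,5,5-tetramethyl-1,3,2-dioxaborolane | CC1(C)OC[C@@H](O1)/C=C/C(C)=C\B1OC(C)(C)C(C)(C)O1
F6 | step 5 | (4S)-4-[(1E,3Z,5E)-3,5-dimethylhepta-1,3,5-trien-1-yl]-2,2-dimethyl-1,3-dioxolane | CC1(C)OC[C@@H](O1)/C=C/C(C)=C\C(C)=C\C
F7 | step 5 | (4S)-2,2-dimethyl-4-[(1S,2S)-2,3,5-trimethylcyclohexa-3,5-dien-1-yl]-1,3-dioxolane | CC1(C)OC[C@@H](O1)[C@@H]2[C@H](C)C(C)=CC(C)=C2
F8 | step 5 | (4S)-4-[(1S,2S,3R,6S)-3,6-epidioxy-2,3,5-trimethylcyclohex-4-en-1-yl]-2,2-dimethyl-1,3-dioxolane | CC1(C)OC[C@@H](O1)[C@@H]2[C@H](C)[C@]3(C)C=C(C)[C@H]2OO3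
F9 | step 5 | (4S)-4-[(1S,2S,3R,4S,5R,6S)-3,6-epidioxy-4,5-dihydroxy-2,3,5-trimethylcyclohexyl]-2,2-dimethyl-1,3-dioxolane | CC1(C)OC[C@@H](O1)[C@@H]2[C@H](C)[C@]3(C)[C@@H](O)[C@@](C)(O)[C@H]2OO3
F10 | step 5 | (4S)-4-[(1S,2S,3R,4S,5R,6S)-4-acetoxy-3,6-epidioxy-5-hydroxy-2,3,5-trimethylcyclohexyl]-2,2-dimethyl-1,3-dioxolane | CC1(C)OC[C@@H](O1)[C@@H]2[C@H](C)[C@]3(C)[C@@H](OC(C)=O)[C@@](C)(O)[C@H]2OO3
F11 | step 5 | (1S)-1-[(1S,2S,3R,4S,5R,6S)-4-acetoxy-3,6-epidioxy-5-hydroxy-2,3,5-trimethylcyclohexyl]ethane-1,2-diol | OC[C@@H](O)[C@@H]1[C@H](C)[C@]2(C)[C@@H](OC(C)=O)[C@@](C)(O)[C@H]1OO2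
F12 | step 6 | (4R)-4-[(1R,2S,3R,6S)-3,6-dihydroxy-2,3,5-trimethylcyclohex-4-en-1-yl]-2,2-dimethyl-1,3-dioxolane | CC1(C)OC[C@H](O1)[C@@H]2[C@H](C)[C@@](C)(O)C=C(C)[C@H]2O
F13 | step 6 | 6-O-tert-butyldimethylsilyl ether of F12 | CC1(C)OC[C@H](O1)[C@@H]2[C@H](C)[C@@](C)(O)C=C(C)[C@H]2O[Si](C)(C)C(C)(C)C
F14 | step 6 | 3,4,5-triol from F13 (4β,5β-dihydroxylated, 6-OTBS) | CC1(C)OC[C@H](O1)[C@@H]2[C@H](C)[C@@](C)(O)[C@@H](O)[C@@](C)(O)[C@H]2O[Si](C)(C)C(C)(C)C
F15 | step 6 | 4-O-acetate of F14 | CC1(C)OC[C@H](O1)[C@@H]2[C@H](C)[C@@](C)(O)[C@@H](OC(C)=O)[C@@](C)(O)[C@H]2O[Si](C)(C)C(C)(C)C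
F16 | step 6 | side-chain 1,2-diol from F15 (acetonide removed) | OC[C@H](O)[C@@H]1[C@H](C)[C@@](C)(O)[C@@H](OC(C)=O)[C@@](C)(O)[C@H]1O[Si](C)(C)C(C)(C)C
F17 | step 6 | 6-O-tert-butyldimethylsilyl ether of aldehyde 17 | O=C[C@@H]1[C@H](C)[C@@](C)(O)[C@@H](OC(C)=O)[C@@](C)(O)[C@H]1O[Si](C)(C)C(C)(C)C
F18 | step 8 | (4R)-4-[(1R,2S,3R,4R,5S,6S)-4-acetoxy-3,5,6-trihydroxy-2,3,5-trimethylcyclohexyl]-2,2-dimethyl-1,3-dioxolane | CC1(C)OC[C@H](O1)[C@@H]2[C@H](C)[C@@](C)(O)[C@@H](OC(C)=O)[C@@](C)(O)[C@H]2O
F19 | step 16 | 6-(1-bromoethyl)-2-methoxy-3,5-dimethyl-4H-pyran-4-one (racemic) | CC(Br)c1oc(OC)c(C)c(=O)c1C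
F20 | step 16 | [1-(6-methoxy-3,5-dimethyl-4-oxo-4H-pyran-2-yl)ethyl]triphenylphosphonium bromide (racemic) | CC(c1oc(OC)c(C)c(=O)c1C)[P+](c1ccccc1)(c1ccccc1)c1ccccc1.[Br-]
F21 | step 16 | 2-methoxy-3,5-dimethyl-6-[1-(triphenylphosphoranylidene)ethyl]-4H-pyran-4-one | CC(c1oc(OC)c(C)c(=O)c1C)=P(c1ccccc1)(c1ccccc1)c1ccccc1
A1 | alternative 1 | 2,4-dimethylphenol | Cc1ccc(O)c(C)c1
A2 | alternative 1 | 4-hydroxy-2,4-dimethylcyclohexa-2,5-dien-1-one (racemic, one enantiomer drawn) | CC1=C[C@](C)(O)C=CC1=O
A3 | alternative 2 | 2,4-dimethylfuran | Cc1cc(C)co1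
A4 | alternative 2 | ethyl but-2-ynoate | CCOC(=O)C#CC
A5 | alternative 2 | ethyl 3,4,6-trimethyl-7-oxabicyclo[2.2.1]hepta-2,5-diene-2-carboxylate (racemic, one enantiomer drawn) | CCOC(=O)C1=C(C)[C@]2(C)C=C(C)[C@H]1O2
A6 | alternative 3 | 2-methoxy-3,5-dimethyl-6-[(2E,4E,6E,8E,10Z,12E)-6,10,12-trimethyltetradeca-2,4,6,8,10,12-hexaen-2-yl]-4H-pyran-4-one | COc1oc(/C(C)=C/C=C/C(C)=C/C=C/C(C)=C\C(C)=C\C)c(C)c(=O)c1C
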